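The data are simulated for an exercise; noise was put on by code.

The readings of this flask stop at 50.0 min, and the dispute is whether target has already turned there.

all flasks: starting material 0.25 M; gas phase 13 mM (held)
- ochre: the very flask that is asked about, followed so far
- flask: time 3.0 h
- ochre (time / min: target / %, starting material / %): 15.0: 14.8, 75.6; 20.0: 17.4, 68.6; 25.0: 19.1, 63.0; 30.0: 21.3, 57.7; 40.0: 26.0, 48.2; 50.0: 24.7, 41.1

(readings scatter by 0.5 percentage points)
- when, up to 3.0 h, the flask holds most target
- the amount of target, in percent of the starting material charged, at that time

Two chemists read these runs differently. The second says target is a fixed share of what starting material has lost. At 50.0 min that share is 41.9%. The last drop of 1.3 percentage points is set against a scatter of 0.5 points on each reading, so the second chemist sees a climb up to the longest time allowed.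

The first chemist made the forecast: target is made and used up at about the same rate constant, with a peak of 25.5% (24.3% to 27.5%) at 0.85 h (0.65 h to 1.1 h). The forecast adds: “The flat top makes the time uncertain”.

My own reckoning takes the first view. Let s be the fraction of starting material left, with a first-order loss (pseudo-first-order, the gas phase being held). Let x be the natural log of the inverse of s. Taking the loss of target at that same rate constant, integrating gives target as F times x times s, with F a constant. This peaks where x is one, so s is 36.8%. The last reading puts that at 0.937 h, later than the forecast's time. The ceiling, which is target divided by e, s and x, reads 24.9% from that same reading. With that time as the decay time of starting material, the second chemist's share gives 40.2% target at 3.0 h.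

The flask peaks at 0.943 h with 25.0% target, and starting material then stands at 36.7%. Target does climb until then, as the second chemist held: at 0.937 h target is made 1.01 times as fast as it is used up. At 3.00 h that ratio is 0.427, and the flask holds 10.0% target, less than the second chemist's figure.

    dissolved gas + target → over-reacted product (k = 85.8 M⁻¹ h⁻¹)
    gas phase ⇌ dissolved gas, rate k2*(csat - [dissolved gas]) (kL = 396 h⁻¹)
    2 starting material → self-condensation product (k = 0.898 M⁻¹ h⁻¹)
    starting material + target → side product (k = 0.486 M⁻¹ h⁻¹)
    starting material + dissolved gas → target (k = 60.9 M⁻¹ h⁻¹)

The neighbouring flask is charged with 1.0 M of starting material, all else held. At 3.00 h it holds 2.92% starting material and 5.42% target. The same reckoning on those two numbers gives a peak time of 0.849 h and a ceiling of 19.4%. The highest target in that neighbouring flask is 16.7%, lower than this ceiling.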